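The readings are calculated with made-up constants; the scatter is artificial.

Late in the Tuesday's run the share of X left has come down from 0.483 at 3.7 h to 0.342 at 7.1 h. The Sunday's flask has the Tuesday's charge, so we take its share at 14 h as that last reading minus a small correction, and reckon just the correction.

| flask | X | E | J | time |
|---|---|---|---|---|
| Tuesday's | 100 mM | 100 mM | 1.00 mM |  |
| Friday's | 40.0 mM | 40.0 mM | 1.00 mM |  |
| Monday's | 100 mM | 100 mM | 1.50 mM |  |
| Wednesday's | 200 mM | 100 mM | 1.00 mM |  |
| Sunday's | 100 mM | 100 mM | 1.00 mM | 14 h |

| Tuesday's run: time / h | Tuesday's run: [X] / mM | Friday's run: time / h | Friday's run: [X] / mM | Monday's run: time / h | Monday's run: [X] / mM | Wednesday's run: time / h | Wednesday's run: [X] / mM |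
|---|---|---|---|---|---|---|---|
| 0.28 | 97.1 | 0.28 | 38.0 | 0.28 | 95.1 | 0.28 | 195.3 |
| 0.54 | 92.2 | 0.54 | 37.2 | 0.54 | 87.9 | 0.54 | 188.1 |
| 1.0 | 82.1 | 1.0 | 32.5 | 1.0 | 74.8 | 1.0 | 173.0 |
| 2.0 | 66.1 | 2.0 | 26.6 | 2.0 | 52.8 | 2.0 | 150.8 |
| 3.7 | 48.3 | 3.7 | 19.1 | 3.7 | 34.5 | 3.7 | 132.5 |
| 7.1 | 34.2 | 7.1 | 14.1 | 7.1 | 27.6 | 7.1 | 125.3 |

(scatter of a reading: 0.5 mM)

- reaction order in [E] at the outset, round the charge of the Tuesday's run, defined at two percent of the X turned into Q
- reaction order in [J] at the outset, round the charge of the Tuesday's run, defined at two percent of the X turned into Q
- the Friday's run starts with 60.0 mM less of X and of E than the Tuesday's run, and with no Q. Compared where both hold the same amount of X, once fifteen percent of what the Friday's run was charged with has turned into Q, is the Friday's run faster, slower or alike (within a tenth)?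
- X in the Sunday's run at 14 h, as a share of the X charged

- Overall: X + E -> Q, with J as catalyst.
- Constant volume, constant temperature.
- Bound and free are read together.
- An order is taken over about fifteen percent of the charge, up and down.

We read the fall-off from the Monday's run, which stands lower at its last reading than the Tuesday's run does. Its slopes, as shares of the charge per hour, over its last two windows are:

0.108 h⁻¹ and then 0.0203 h⁻¹

Their midpoints lie 2.55 h apart, which gives an apparent first-order constant for the slope:

fall-off constant = 0.654 h⁻¹

If the Tuesday's slope dies at that constant, its last window, a fall of 0.141, gives what remains: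

tail = fall / (exp(constant × window) − 1) = 0.0171

Of this tail, the share of the charge still to turn after the last reading, nearly all has turned by 14 h on that constant, since the time from the last reading to then spans 4.51 lifetimes. The share left would be 0.325.

The weak link is the constant itself. The Monday's two earlier windows read 0.529 h⁻¹, lower than the later reading. So in the Monday's run the apparent constant rises from one reading to the next, and if the Tuesday's slope steepens likewise after its last reading, a constant held fixed overstates the tail. We commit, as an estimate, to the middle between 0.325 and the last reading: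

share at 14 h = 0.333

The forecast gives 0.35 for the order in E, 1 for the order in J, faster for the Friday's run and 28 % for the share, lower than our figure, on the ground that “Tuesday should level off near 28%, judging from Monday's plateau.”

The Sunday's flask holds 33.8 % of its charged X at 14 h, with orders of 0.21 in E and 0.69 in J, and the Friday's run is faster where both runs hold the same amount of X.

    Qa + X → JX (339.8 M⁻¹ h⁻¹)
    JX + E → Q + Qa (860.4 M⁻¹ h⁻¹)
    J → Qa (5.940 h⁻¹)
    E → Gu (0.1562 h⁻¹)

That share stands 0.00447 of the charge below the Tuesday's last reading, whose scatter is 0.00500 of the charge, and that gap is less than the tail of 0.0171. The Friday's run has turned half of its charge into Q at 3.48 h against 3.43 h for the Tuesday's run, and on its own last window the same constant gives a tail of 0.0152 of its charge.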